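**The bound.** The noon run cannot hold more complex with one exchanged than 0.500 of the starting complex charged, since each exchange spends one incoming ligand and that is the ligand charged per starting complex. In the noon run incoming ligand is the limiting reagent: its 7.5 mM stands below the 12.0 mM of starting complex that the protic impurity can leave.

| flask | starting complex | incoming ligand | protic impurity | remark | time |
|---|---|---|---|---|---|
| noon | 15 mM | 7.5 mM | 3 mM | run made earlier |  |
| summer | 15 mM | 11 mM | 3 mM | run made earlier |  |
| dawn | 30 mM | 15 mM | 3 mM | run made earlier |  |
| flask | 15 mM | 15.0 mM | 3.00 mM |  | 25 min |

| run | time / min | complex with one exchanged / % | starting complex / % |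
|---|---|---|---|
| noon | 1.33 | 5 | 85 |
| noon | 2.50 | 10 | 76 |
| noon | 4.00 | 17 | 70 |
| noon | 8.00 | 19 | 56 |
| noon | 15.0 | 29 | 44 |
| summer | 1.33 | 5 | 82 |
| summer | 4.00 | 22 | 57 |
| summer | 8.00 | 30 | 39 |
| summer | 10.0 | 35 | 44 |
| summer | 15.0 | 40 | 31 |
| dawn | 1.33 | 14 | 79 |
| dawn | 2.50 | 19 | 69 |
| dawn | 4.00 | 20 | 62 |
| dawn | 8.00 | 34 | 53 |
| dawn | 15.0 | 37 | 50 |

(each reading ± 2 percentage points)

- the earlier runs were read with a standard deviation of 2 percentage points
- what may be going on: starting complex + incoming ligand <-> leaving ligand + complex with one exchanged; protic impurity + starting complex -> quenched substrate; complex with one exchanged <-> isomer of the product; complex with one exchanged + incoming ligand <-> leaving ligand + complex with two exchanged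

- equivalents of incoming ligand to starting complex, everything else as given, that leave most complex with one exchanged at 25 min
- the amount of complex with one exchanged then, in percent of the starting complex charged
- the amount of complex with one exchanged with the amounts as given

**Ligand yield.** So I read each run against its ligand. At 15.0 min, noon shows 0.580 of its charged ligand standing as complex with one exchanged, and summer shows 0.545. I carry their mean, the ligand yield, 0.563.

**The crossing.** Starting complex and complex with one exchanged together stand at 73.0% and 71.0% of the charge in those readings, so I take a roof of 0.720. Yield times equivalents, the ligand line, meets that roof at 1.28 equivalents; this is a meeting of two lines read from the runs, not a point where incoming ligand runs out. Below it I reckon by the ligand line, above it by the roof. The flask has 1.00 equivalents, so it follows the ligand line.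

**Weak link.** The yield comes from 15.0 min and from below one equivalent. Extended along its fall from noon to summer, it reaches 0.506 at one equivalent. I judge that the later minutes add between nothing and the 10 percentage points that summer gained from 8.00 min to 15.0 min. Taking the middle, I commit to 0.556.

**The forecast.** It says 43% (37% to 49%) as given, and 50% at 1.7 equiv equivalents, on this ground: “More ligand overcomes the reversibility, but double exchange then erodes the product”.

**The result.** The flask gives 52.0%, and the best is 58.3% at 1.86 equiv equivalents, so my crossing lies low.

    starting complex + incoming ligand ⇌ leaving ligand + complex with one exchanged (K = 14.0, k = 11.0 /M/min)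
    protic impurity + starting complex → quenched substrate (k = 21.0 /M/min)
    complex with one exchanged ⇌ isomer of the product (K = 0.180, k = 0.160 /min)
    complex with one exchanged + incoming ligand ⇌ leaving ligand + complex with two exchanged (K = 0.200, k = 25.0 /M/min)

**What ran.** In the flask, starting complex falls from 63.7% at 2.50 min to 15.7% at 25.0 min, while 30% of the incoming ligand remains. The second exchange runs back at 97% of its forward turnover, complex with two exchanged stands at 4.44%, and the flask's ligand yield is 0.520.

**Next flask.** The neighbour with 38 mM of incoming ligand lies above the crossing: its ligand line gives 1.43, over the roof, so I read 0.720. That neighbour computes to 57.3%, with 17.1% as complex with two exchanged.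

Readings and results stem from a simulated flask for an exercise; scatter was added.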